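**Retrosynthetic overview**

1. The target is 13-acetoxy-7,9-bis(angeloyloxy)longipinan-1-one. The esters go on last; the 7,9-trans diol comes from a C9-OH-directed reduction of a C7 ketone in the tricyclic 1,7-diketone 19.
2. Enabling feature: the C1 ketone and the C7 oxygen are 1,5-related through C11–C5–C6. C5–C11 is an edge of the cyclobutane (C4–C5–C11–C10) and C6–C7 is a bond of the seven-membered ring (C4–C5–C6–C7–C8–C9–C10), so both are the two new bonds of one enol–alkene [2+2], and C7–C11 is a retro-aldol bond.
3. Key disconnection: 19 ⇐ hydrindane β-diketone 17 (six-membered ring C1–C2–C3–C4–C10–C11, five-membered ring C11–C7–C8–C9–C10) carrying the C5=C6 alkene on C4. Light forms C5–C11 and C6–C7; strain release in the bicyclo[2.2.0]hexane photoadduct cleaves C7–C11.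
4. 17 ⇐ cis-fused lactone 8 ⇐ Diels–Alder of the (R)-butenolide 5 (C9 stereocentre) with silyloxydiene 7, which sets C10, C4 and C3; 5 ⇐ aldehyde 1 + methyl propiolate 2.
5. Ring order: six-membered ring (step 4) → temporary five-membered ring (step 12) → cyclobutane, then seven-membered ring last (step 13), with the five-membered ring opened in the same operation.

Key step: step 13

Remark: carbons carry the locants of the target skeleton (longipinane numbering: C1 ketone, C2, C3 with CH3-12, C4 and C11 cyclobutane bridgeheads, C5, C6 with CH3-14 and CH2OAc-13, C7, C8, C9, C10 with CH3-15); compounds 1, 2 and 6 are taken as commercial; TBS = tert-butyldimethylsilyl.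

**Step 1**
Reactants: 1 3-[(tert-butyldimethylsilyl)oxy]propanal; 2 methyl propiolate
Product: 3 methyl (R)-6-[(TBS)oxy]-4-hydroxyhex-2-ynoate
Conditions: ProPhenol ligand (20 mol %, the enantiomer that gives the R carbinol), Me2Zn, Ph3PO, toluene, 4 °C
Reagents that add atoms: none
Why: Zinc–ProPhenol-catalysed asymmetric alkynylation of the aldehyde by the zinc propiolate, in which the dinuclear zinc catalyst selects the aldehyde face and sets C9 as R.

**Step 2**
Reactants: 3 methyl (R)-6-[(TBS)oxy]-4-hydroxyhex-2-ynoate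
Product: 5 (R)-5-{2-[(TBS)oxy]ethyl}-4-methylfuran-2(5H)-one, via Z-hydroxy enoate 4 (not isolated)
Conditions: Me2CuLi (2.2 equiv), THF, −78 °C; then aq. NH4Cl, rt
Reagents that add atoms: lithium dimethylcuprate, [Li+].C[Cu-]C
Why: syn-Carbocupration (conjugate addition) of the ynoate places the new methyl (C15) and copper on the same side, so the carbinol and ester are cis and the Z-hydroxy ester should lactonise on work-up, with C9 untouched.

**Step 3**
Reactants: 6 (E)-pent-3-en-2-one
Product: 7 (E)-2-[(TBS)oxy]penta-1,3-diene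
Conditions: TBSOTf, Et3N, CH2Cl2, 0 °C
Reagents that add atoms: tert-butyldimethylsilyl triflate, CC(C)(C)[Si](C)(C)OS(=O)(=O)C(F)(F)F
Why: Soft enolisation and O-silylation on the methyl side of the ketone gives the cross-conjugated silyloxydiene with the E geometry of the enone retained.

**Step 4**
Reactants: 5 (R)-5-{2-[(TBS)oxy]ethyl}-4-methylfuran-2(5H)-one; 7 (E)-2-[(TBS)oxy]penta-1,3-diene
Product: 8 cis-fused lactone 5-[(TBS)oxy]-3-{2-[(TBS)oxy]ethyl}-3a,7-dimethyl-3a,4,7,7a-tetrahydro-2-benzofuran-1(3H)-one (3-side chain cis to the 3a-methyl, 7-methyl cis to the lactone carbonyl)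
Conditions: 7 (3 equiv), toluene, BHT (cat.), sealed tube, 170 °C
Reagents that add atoms: none
Why: Thermal Diels–Alder reaction in which the 2-silyloxy group and the terminal methyl of the diene both direct C3 to the lactone α-carbon C4 and C11 to C10, and the diene adds anti to the C9 side chain and endo to the lactone carbonyl, which sets C10, C4 and C3 relative to C9.

**Step 5**
Reactants: 8 cis-fused lactone
Product: 9 the corresponding lactol (anomer mixture at C5)
Conditions: DIBAL-H (1.1 equiv), CH2Cl2, −78 °C; Rochelle salt work-up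
Reagents that add atoms: none
Why: Partial reduction of the γ-lactone stops at the tetrahedral aluminium acetal at low temperature, while the silyl enol ether masks the C1 ketone.

**Step 6**
Reactants: 9 lactol
Product: 10 ethyl (E)-3-[4-[(TBS)oxy]-2-{(R)-1-hydroxy-3-[(TBS)oxy]propyl}-2,6-dimethylcyclohex-4-en-1-yl]-2-methylprop-2-enoate
Conditions: Ph3P=C(CH3)CO2Et, PhCO2H (cat.), toluene, 90 °C
Reagents that add atoms: ethyl 2-(triphenylphosphoranylidene)propanoate, CCOC(=O)C(C)=P(c1ccccc1)(c1ccccc1)c1ccccc1
Why: Wittig olefination of the open hydroxy-aldehyde form of the lactol with a stabilised ylide should give the E-trisubstituted C5=C6 enoate and free the C9 hydroxyl.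

**Step 7**
Reactants: 10 hydroxy enoate
Product: 11 the C9 TBS ether of 10
Conditions: TBSOTf, 2,6-lutidine, CH2Cl2, −78 to 0 °C
Reagents that add atoms: tert-butyldimethylsilyl triflate, CC(C)(C)[Si](C)(C)OS(=O)(=O)C(F)(F)F
Why: Silylation of the hindered secondary alcohol with the silyl triflate, a standard protection that blocks C9–O until the directed reduction.

**Step 8**
Reactants: 11 silylated enoate
Product: 12 the E allylic alcohol (C13–OH)
Conditions: DIBAL-H (2.5 equiv), CH2Cl2, −78 °C
Reagents that add atoms: none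
Why: 1,2-Reduction of the enoate to the allylic alcohol with DIBAL-H, to which the silyl ethers and the silyl enol ether are inert.

**Step 9**
Reactants: 12 allylic alcohol
Product: 13 the E allylic acetate
Conditions: Ac2O, pyridine, DMAP (cat.), CH2Cl2, 0 °C
Reagents that add atoms: acetic anhydride, CC(=O)OC(C)=O
Why: Acetylation of the primary alcohol installs the final C13 acetate early, since it should survive every later step.

**Step 10**
Reactants: 13 allylic acetate
Product: 14 (E)-3-[2-{(R)-1-[(TBS)oxy]-3-hydroxypropyl}-2,6-dimethyl-4-oxocyclohexyl]-2-methylallyl acetate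
Conditions: HF·pyridine, pyridine, THF, 0 °C to rt
Reagents that add atoms: none
Why: Fluoride desilylation cleaves the silyl enol ether and the primary silyl ether much faster than the hindered secondary C9 silyl ether, unmasking the C1 ketone and the C7 alcohol.

**Step 11**
Reactants: 14 keto alcohol
Product: 15 the corresponding C7 carboxylic acid
Conditions: TEMPO (cat.), PhI(OAc)2, MeCN/pH 7 buffer, rt
Reagents that add atoms: water, O
Why: TEMPO/PhI(OAc)2 oxidation of the primary alcohol through the aldehyde hydrate to the acid, which leaves ketone, acetate and alkene untouched.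

**Step 12**
Reactants: 15 keto acid
Product: 17 (E)-3-[1-[(TBS)oxy]-3-hydroxy-6,7a-dimethyl-4-oxo-2,4,5,6,7,7a-hexahydro-1H-inden-7-yl]-2-methylallyl acetate (enol form of the hydrindane β-diketone), via pentafluorophenyl ester 16 (not isolated)
Conditions: C6F5OH, EDC·HCl, CH2Cl2, 0 °C; then MgBr2·OEt2, iPr2NEt, CH2Cl2, rt
Reagents that add atoms: none
Why: Intramolecular crossed Claisen C-acylation under soft enolisation, in which the magnesium enolate of the C1 ketone forms reversibly and only its C11 terminus can reach the activated ester, closing the five-membered ring as an enolised β-diketone.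

**Step 13**
Reactants: 17 enolised hydrindane β-diketone
Product: 19 13-acetoxy-9-[(TBS)oxy]longipinane-1,7-dione, via cyclobutanol photoadduct 18 (not isolated)
Conditions: hν (medium-pressure Hg lamp, Pyrex, λ > 290 nm), degassed cyclohexane (2 mM), rt
Reagents that add atoms: none
Why: Excitation of the enolised β-diketone (O=C1–C11=C7–OH) gives the triplet vinylogous acid, whose C11 should add to C5 of the alkene held 1,3-diaxially above it, and the 1,4-diradical (tertiary C6, hydroxy-substituted C7) collapses to cyclobutanol 18, a bicyclo[2.2.0]hexane whose strain drives retro-aldol cleavage of C7–C11 to the 1,5-diketone. The closest known reaction type is the intramolecular de Mayo reaction (enol–alkene [2+2] photocycloaddition followed by retro-aldol two-carbon expansion of a cyclopentane-fused enol). The cyclobutane C4–C5–C11–C10 closes first by the C11–C5 bond (parallel, 1,3-diaxial mode), the seven-membered ring C4–C5–C6–C7–C8–C9–C10 closes last by C6–C7 radical recombination, and the five-membered ring is opened again by the fragmentation. C5 and C11 are fixed by the tether (the alkenyl group sits on the ring face that also carries C9, and the bridgehead enol is protonated on its only open face), and C6 by suprafacial addition of the E alkene, which puts CH3 on the concave and CH2OAc on the convex face of the bicyclo[2.2.0]hexane; rotation in the triplet diradical should let any Z alkene formed by sensitised isomerisation converge on the same, less crowded isomer. The step needs the parallel instead of the crossed (rule-of-five) mode and reaction through the C7 enol instead of the C1 enol: the first is secured because C5 lies over C11 and cannot reach C7 and because the fully substituted C6 terminus resists bonding to the fully substituted C11, the second because the C1-enol mode would need a two-carbon bridge across the bicyclo[2.2.0]hexane.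

**Step 14**
Reactants: 19 silylated tricyclic diketone
Product: 20 13-acetoxy-9-hydroxylongipinane-1,7-dione
Conditions: HF (48 % aq.), MeCN, 0 °C to rt
Reagents that add atoms: none
Why: Acidic fluoride desilylation of the C9 silyl ether, under which the β-hydroxy ketone and the acetate should be stable.

**Step 15**
Reactants: 20 β-hydroxy diketone
Product: 21 13-acetoxy-7,9-dihydroxylongipinan-1-one (7,9-trans diol)
Conditions: Me4NBH(OAc)3, MeCN/AcOH (1:1), −30 °C
Reagents that add atoms: none
Why: Evans–Saksena directed reduction, in which the C9 hydroxyl binds the triacetoxyborohydride and delivers hydride across the ring to its own face of the C7 ketone to give the trans diol, while the C1 ketone has no β-hydroxyl and should not react.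

**Step 16**
Reactants: 21 diol
Product: 22 13-acetoxy-7,9-bis(angeloyloxy)longipinan-1-one (target)
Conditions: angelic acid, 2,4,6-trichlorobenzoyl chloride, Et3N, toluene, rt; then 21, toluene, 80 °C (no DMAP)
Reagents that add atoms: angelic acid ((Z)-2-methylbut-2-enoic acid), C/C=C(/C)C(O)=O
Why: Yamaguchi-type esterification through the mixed anhydride of angelic acid without DMAP, a protocol for hindered alcohols that keeps the Z double bond, should acylate both secondary alcohols.

**Compound list**

1 | 3-[(tert-butyldimethylsilyl)oxy]propanal | O=CCCO[Si](C)(C)C(C)(C)C | starting material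
2 | methyl propiolate | C#CC(=O)OC | starting material
3 | methyl (R)-6-[(TBS)oxy]-4-hydroxyhex-2-ynoate | CC(C)(C)[Si](C)(C)OCC[C@@H](O)C#CC(=O)OC | intermediate
4 | methyl (R,Z)-6-[(TBS)oxy]-4-hydroxy-3-methylhex-2-enoate (not isolated) | CC(C)(C)[Si](C)(C)OCC[C@@H](O)/C(C)=C\C(=O)OC | intermediate
5 | (R)-5-{2-[(TBS)oxy]ethyl}-4-methylfuran-2(5H)-one | CC(C)(C)[Si](C)(C)OCC[C@@H](O1)C(C)=CC1=O | intermediate
6 | (E)-pent-3-en-2-one | C/C=C/C(C)=O | starting material
7 | (E)-2-[(TBS)oxy]penta-1,3-diene | C=C(O[Si](C)(C)C(C)(C)C)/C=C/C | intermediate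
8 | cis-fused Diels–Alder lactone, 5-[(TBS)oxy]-3-{2-[(TBS)oxy]ethyl}-3a,7-dimethyl-3a,4,7,7a-tetrahydro-2-benzofuran-1(3H)-one | CC(C)(C)[Si](C)(C)OCC[C@H]1OC(=O)[C@@H]2[C@H](C)C=C(O[Si](C)(C)C(C)(C)C)C[C@]12C | intermediate
9 | lactol of 8 (anomer mixture) | CC(C)(C)[Si](C)(C)OCC[C@H]1OC(O)[C@@H]2[C@H](C)C=C(O[Si](C)(C)C(C)(C)C)C[C@]12C | intermediate
10 | ethyl (E)-3-[4-[(TBS)oxy]-2-{(R)-1-hydroxy-3-[(TBS)oxy]propyl}-2,6-dimethylcyclohex-4-en-1-yl]-2-methylprop-2-enoate | CC(C)(C)[Si](C)(C)OCC[C@@H](O)[C@@]1(C)CC(O[Si](C)(C)C(C)(C)C)=C[C@@H](C)[C@H]1/C=C(\C)C(=O)OCC | intermediate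
11 | C9 TBS ether of 10 | CC(C)(C)[Si](C)(C)OCC[C@@H](O[Si](C)(C)C(C)(C)C)[C@@]1(C)CC(O[Si](C)(C)C(C)(C)C)=C[C@@H](C)[C@H]1/C=C(\C)C(=O)OCC | intermediate
12 | E allylic alcohol from 11 | CC(C)(C)[Si](C)(C)OCC[C@@H](O[Si](C)(C)C(C)(C)C)[C@@]1(C)CC(O[Si](C)(C)C(C)(C)C)=C[C@@H](C)[C@H]1/C=C(\C)CO | intermediate
13 | E allylic acetate from 12 | CC(C)(C)[Si](C)(C)OCC[C@@H](O[Si](C)(C)C(C)(C)C)[C@@]1(C)CC(O[Si](C)(C)C(C)(C)C)=C[C@@H](C)[C@H]1/C=C(\C)COC(C)=O | intermediate
14 | (E)-3-[2-{(R)-1-[(TBS)oxy]-3-hydroxypropyl}-2,6-dimethyl-4-oxocyclohexyl]-2-methylallyl acetate | OCC[C@@H](O[Si](C)(C)C(C)(C)C)[C@@]1(C)CC(=O)C[C@@H](C)[C@H]1/C=C(\C)COC(C)=O | intermediate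
15 | C7 carboxylic acid from 14 | OC(=O)C[C@@H](O[Si](C)(C)C(C)(C)C)[C@@]1(C)CC(=O)C[C@@H](C)[C@H]1/C=C(\C)COC(C)=O | intermediate
16 | pentafluorophenyl ester of 15 (not isolated) | O=C(Oc1c(F)c(F)c(F)c(F)c1F)C[C@@H](O[Si](C)(C)C(C)(C)C)[C@@]1(C)CC(=O)C[C@@H](C)[C@H]1/C=C(\C)COC(C)=O | intermediate
17 | hydrindane β-diketone, drawn as the C7 enol | O=C1C[C@@H](C)[C@@H](/C=C(\C)COC(C)=O)[C@@]2(C)[C@H](O[Si](C)(C)C(C)(C)C)CC(O)=C12 | intermediate
18 | cyclobutanol photoadduct with the bicyclo[2.2.0]hexane core (not isolated) | O[C@]15C[C@@H](O[Si](C)(C)C(C)(C)C)[C@]2(C)[C@@H]3[C@@H]([C@@]25C(=O)C[C@H]3C)[C@@]1(C)COC(C)=O | intermediate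
19 | 13-acetoxy-9-[(TBS)oxy]longipinane-1,7-dione | O=C1C[C@@H](O[Si](C)(C)C(C)(C)C)[C@]2(C)[C@@H]3[C@@H]([C@H]2C(=O)C[C@H]3C)[C@@]1(C)COC(C)=O | intermediate
20 | 13-acetoxy-9-hydroxylongipinane-1,7-dione | O=C1C[C@@H](O)[C@]2(C)[C@@H]3[C@@H]([C@H]2C(=O)C[C@H]3C)[C@@]1(C)COC(C)=O | intermediate
21 | 13-acetoxy-7,9-dihydroxylongipinan-1-one | O[C@@H]1C[C@@H](O)[C@]2(C)[C@@H]3[C@@H]([C@H]2C(=O)C[C@H]3C)[C@@]1(C)COC(C)=O | intermediate
22 | 13-acetoxy-7,9-bis(angeloyloxy)longipinan-1-one | C/C=C(/C)C(=O)O[C@@H]1C[C@@H](OC(=O)/C(C)=C\C)[C@]2(C)[C@@H]3[C@@H]([C@H]2C(=O)C[C@H]3C)[C@@]1(C)COC(C)=O | target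

**Totals and risks**

Total step count: 16. Longest linear sequence: 15 steps (steps 1, 2, 4–16).

Step 13. Unproductive decay of the excited chelated enol, reaction through the C1-enol tautomer, or crossed closure of the diradical could erode the photocascade. The fallback fixes the enol and separates cycloaddition from fragmentation. It sets out from 17: O-acylation with benzyl chloroformate (pyridine, CH2Cl2, 0 °C) and separation of the regioisomers should give the C7 enol benzyl carbonate F1, in which only the C11=C7 double bond can react. Irradiation (Pyrex, cyclohexane) should give the cyclobutyl carbonate F2. Hydrogenolysis (H2, Pd/C, EtOAc) frees the cyclobutanol, which fragments by retro-aldol, and the route is rejoined at 19.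

Step 4. Slow cycloaddition at the β,β-disubstituted butenolide could let thermal decomposition of the diene win. The fallback is a stepwise ionic annulation. It sets out from 5 and 7: Mukaiyama–Michael addition (TiCl4, CH2Cl2, −78 °C) should give the enone lactone F3. Intramolecular Michael addition of the lactone enolate (t-BuOK cat., THF, −20 °C) closes the cyclohexanone F4. Kinetic enolisation on the C2 side with LDA/TBSCl (THF, −78 °C) returns to 8.

Step 16. Incomplete acylation of two neopentyl-type secondary alcohols and Z-to-E isomerisation of the activated angeloyl donor are the likely failures. The fallback builds the Z alkenes on the substrate. It sets out from 21: esterification with 2-[bis(2,2,2-trifluoroethoxy)phosphoryl]propanoic acid (DCC, DMAP, CH2Cl2) should give the bis(phosphonopropionate) F5. A double Still–Gennari olefination with acetaldehyde (KHMDS, 18-crown-6, THF, −78 °C) then forms both Z-2-methylbut-2-enoates and arrives at 22.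

**Further compounds**

F1 | step 13 | C7 enol benzyl carbonate of 17 | O=C1C[C@@H](C)[C@@H](/C=C(\C)COC(C)=O)[C@@]2(C)[C@H](O[Si](C)(C)C(C)(C)C)CC(OC(=O)OCc3ccccc3)=C12
F2 | step 13 | cyclobutyl benzyl carbonate photoadduct (O-benzyloxycarbonyl derivative of 18) | O=C(OCc1ccccc1)O[C@]15C[C@@H](O[Si](C)(C)C(C)(C)C)[C@]2(C)[C@@H]3[C@@H]([C@@]25C(=O)C[C@H]3C)[C@@]1(C)COC(C)=O
F3 | step 4 | 4-methyl-4-[(E)-2-oxopent-3-en-1-yl]-5-{2-[(TBS)oxy]ethyl}dihydrofuran-2(3H)-one (side chains trans) | CC(C)(C)[Si](C)(C)OCC[C@H]1OC(=O)C[C@]1(C)CC(=O)/C=C/C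
F4 | step 4 | cis-fused keto lactone, 3-{2-[(TBS)oxy]ethyl}-3a,7-dimethylhexahydro-2-benzofuran-1,5-dione | CC(C)(C)[Si](C)(C)OCC[C@H]1OC(=O)[C@@H]2[C@H](C)CC(=O)C[C@]12C
F5 | step 16 | 7,9-bis{2-[bis(2,2,2-trifluoroethoxy)phosphoryl]propanoate} of 21 | CC(C(=O)O[C@@H]1C[C@@H](OC(=O)C(C)P(=O)(OCC(F)(F)F)OCC(F)(F)F)[C@]2(C)[C@@H]3[C@@H]([C@H]2C(=O)C[C@H]3C)[C@@]1(C)COC(C)=O)P(=O)(OCC(F)(F)F)OCC(F)(F)F
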